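**Retrosynthetic overview**
1. Target 14 ⇐ 12 by oxidising the isopropenyl methyl group to CHO (two steps); 12 ⇐ 10 by catalyst-controlled reduction of the C5 acetyl group and senecioylation.
2. 10 ⇐ aldehyde 3 + γ-acyloxyallyl chloride 6 in one flask: C2–C3 by asymmetric chromium-catalysed allylation, then O1–C7a by alkoxide SNAr once the isovaleryl group has moved from the C2 oxygen to the C3 oxygen. The dihydrofuran ring is the only ring formed; the benzene ring is bought.
3. Enabling feature: on the benzene ring the C5 carbon substituent is para to C7a and the C3 carbinol carbon is ortho to it. Kept at the ketone level (acetyl), C5 makes C7a–F an SNAr site, and the vicinal syn C2–O/C3–O pair lets the C3 ester of the target first serve as the mask of the C2 oxygen.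
4. 3 ⇐ 5-bromo-2-fluorobenzaldehyde (Stille acetylation); 6 ⇐ methacrolein + isovaleryl chloride.

Key step: step 3

Assumption: the catalyst made from CrCl3 and the (S,S)-salen ligand is taken to deliver the allyl unit to the Si face of the aldehyde (the face that leads to 2R,3R); the sense is to be checked on the first run and the (R,R)-ligand used if it is the opposite. Compound 6 is used as an E/Z mixture.

**Step 1**
Reactants: 1 5-bromo-2-fluorobenzaldehyde
Product: 3 5-acetyl-2-fluorobenzaldehyde, via enol ether 2 (not isolated)
Conditions: PdCl2(PPh3)2 (3 mol%), toluene, 100 °C; then 1 M HCl, THF, 20 °C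
Reagents that add atoms: tributyl(1-ethoxyvinyl)stannane, CCCC[Sn](CCCC)(CCCC)C(=C)OCC; water, O
Why: Migita–Kosugi–Stille coupling (zerovalent palladium inserts into C–Br, not C–F) with the stannane as an acetyl anion equivalent, then acid hydrolysis of enol ether 2, should leave the aldehyde untouched; no stereocentre is formed.

**Step 2**
Reactants: 4 methacrolein; 5 isovaleryl chloride
Product: 6 3-chloro-2-methylprop-1-en-1-yl 3-methylbutanoate (E/Z mixture)
Conditions: ZnCl2 (2 mol%), CH2Cl2, −10 to 20 °C; distillation
Reagents that add atoms: none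
Why: ZnCl2-catalysed addition of an acyl chloride across an enal (O-acylation, chloride to the terminal carbon, any 1,2-adduct equilibrating by allylic transposition) is the established route to 3-halopropenyl esters, and the E/Z mixture is acceptable because the chromium step is stereoconvergent.

**Step 3**
Reactants: 3 5-acetyl-2-fluorobenzaldehyde; 6 3-chloro-2-methylprop-1-en-1-yl 3-methylbutanoate
Product: 10 (2R,3R)-5-acetyl-2-(prop-1-en-2-yl)-2,3-dihydro-1-benzofuran-3-yl 3-methylbutanoate, via silyl ether 7 (not isolated), via C3 alkoxide 8 (not isolated), via C2 alkoxide 9 (not isolated)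
Conditions: CrCl3 (10 mol%), (S,S)-N,N'-bis(3,5-di-tert-butylsalicylidene)cyclohexane-1,2-diamine (20 mol%), Et3N (40 mol%), Mn powder (3 equiv), Me3SiCl (1.5 equiv), MeCN, 20 °C; then CsF (3 equiv), DMF, 40 °C, same flask
Reagents that add atoms: none
Why: Proposed new method: Mn reduces the CrCl3–salen complex to divalent chromium, two equivalents of which turn allylic chloride 6 into a γ-acyloxyallyl complex of trivalent chromium that adds through its oxygen-bearing carbon to the aldehyde of 3 to forge C2–C3, Me3SiCl releasing silyl ether 7 and turning the metal over; fluoride then unmasks C3 alkoxide 8, the isovaleryl group migrates from the C2 oxygen to the C3 oxygen through a five-membered orthoester-type intermediate, and the C2 alkoxide of 9 attacks the fluorine-bearing carbon para to the acetyl group (addition–elimination through a Meisenheimer anion) to forge O1–C7a. The closest known reaction types are the salen–chromium-catalysed Nozaki–Hiyama–Kishi α-hydroxyallylation of aldehydes with 3-halopropenyl esters, the base-induced 1,2-acyl shift of vicinal diol monoesters and the intramolecular SNAr etherification of 4-fluoroaryl ketones; their union in one flask is what is new. The dihydrofuran ring closes by a 5-exo-trig addition–elimination at an aromatic carbon. C2 and C3 are both set in the C–C bond formation: the syn relationship (cis in the ring) is the intrinsic preference of salen–chromium allylations whatever the E/Z composition of 6, the absolute sense comes from the ligand, and neither centre is touched by the acyl shift or the ring closure. The allylation needs aldehyde-over-ketone, γ-over-α, syn-over-anti and facial selectivity, which the chemoselectivity of allylchromium reagents and the catalyst should secure, and the closure needs only one of the two interconverting alkoxides to react, which is secured because 8 could only close a four-membered ring whereas 9 closes a five-membered one onto a carbon activated by the para acetyl group. The fluoride lost in the ring closure re-enters the desilylation, so little free base is present and E2 loss of the C3 ester to the benzofuran should be held back.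

**Step 4**
Reactants: 10 (2R,3R)-5-acetyl-2-(prop-1-en-2-yl)-2,3-dihydro-1-benzofuran-3-yl 3-methylbutanoate
Product: 11 (2R,3R)-5-[(1S)-1-hydroxyethyl]-2-(prop-1-en-2-yl)-2,3-dihydro-1-benzofuran-3-yl 3-methylbutanoate
Conditions: (R)-2-methyl-CBS-oxazaborolidine (0.2 equiv), catecholborane (1.5 equiv), toluene, −78 to −40 °C; MeOH, then aq NaHCO3
Reagents that add atoms: none
Why: Corey–Bakshi–Shibata reduction, in which the (R)-oxazaborolidine binds the ketone with the aryl group as the large substituent and should deliver hydride to give the (S)-carbinol under catalyst control, while catecholborane at low temperature touches neither the ester nor the isopropenyl group.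

**Step 5**
Reactants: 11 (2R,3R)-5-[(1S)-1-hydroxyethyl]-2-(prop-1-en-2-yl)-2,3-dihydro-1-benzofuran-3-yl 3-methylbutanoate
Product: 12 (1S)-1-[(2R,3R)-3-[(3-methylbutanoyl)oxy]-2-(prop-1-en-2-yl)-2,3-dihydro-1-benzofuran-5-yl]ethyl 3-methylbut-2-enoate
Conditions: pyridine, DMAP (0.1 equiv), CH2Cl2, 0 °C
Reagents that add atoms: 3-methylbut-2-enoyl chloride, CC(C)=CC(Cl)=O
Why: DMAP-catalysed acylation of the secondary alcohol proceeds with retention at the carbinol centre, and pyridine in place of a trialkylamine should keep vinylketene formation, and with it deconjugation of the senecioyl group, low.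

**Step 6**
Reactants: 12 (1S)-1-[(2R,3R)-3-[(3-methylbutanoyl)oxy]-2-(prop-1-en-2-yl)-2,3-dihydro-1-benzofuran-5-yl]ethyl 3-methylbut-2-enoate
Product: 13 (1S)-1-[(2R,3R)-2-(3-hydroxyprop-1-en-2-yl)-3-[(3-methylbutanoyl)oxy]-2,3-dihydro-1-benzofuran-5-yl]ethyl 3-methylbut-2-enoate
Conditions: SeO2 (0.3 equiv), t-BuOOH (3 equiv), CH2Cl2, 0 to 20 °C
Reagents that add atoms: selenium dioxide (oxygen carrier), O=[Se]=O; tert-butyl hydroperoxide (terminal oxygen source), CC(C)(C)OO
Why: Catalytic SeO2/t-BuOOH allylic oxidation (ene reaction, then [2,3]-sigmatropic shift) should attack the electron-rich 1,1-disubstituted isopropenyl group at its methyl group, a transformation with precedent on isopropenyl dihydrobenzofurans, and leave the electron-poor senecioate alkene alone; over-oxidation only leads to 14.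

**Step 7**
Reactants: 13 (1S)-1-[(2R,3R)-2-(3-hydroxyprop-1-en-2-yl)-3-[(3-methylbutanoyl)oxy]-2,3-dihydro-1-benzofuran-5-yl]ethyl 3-methylbut-2-enoate
Product: 14 (1S)-1-[(2R,3R)-3-[(3-methylbutanoyl)oxy]-2-(3-oxoprop-1-en-2-yl)-2,3-dihydro-1-benzofuran-5-yl]ethyl 3-methylbut-2-enoate
Conditions: Dess–Martin periodinane (1.3 equiv), NaHCO3, CH2Cl2, 0 to 20 °C
Reagents that add atoms: none
Why: Dess–Martin oxidation of the primary allylic alcohol to the enal under buffered conditions should touch no stereocentre and no ester.

**Compound list**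
1 | 5-bromo-2-fluorobenzaldehyde | O=Cc1cc(Br)ccc1F | starting material
2 | 5-(1-ethoxyethenyl)-2-fluorobenzaldehyde | C=C(OCC)c1ccc(F)c(C=O)c1 | intermediate
3 | 5-acetyl-2-fluorobenzaldehyde | CC(=O)c1ccc(F)c(C=O)c1 | intermediate
4 | methacrolein (2-methylprop-2-enal) | C=C(C)C=O | starting material
5 | isovaleryl chloride (3-methylbutanoyl chloride) | CC(C)CC(Cl)=O | starting material
6 | 3-chloro-2-methylprop-1-en-1-yl 3-methylbutanoate (E/Z mixture, E isomer drawn) | ClC/C(C)=C/OC(=O)CC(C)C | intermediate
7 | (1R,2R)-1-(5-acetyl-2-fluorophenyl)-3-methyl-1-[(trimethylsilyl)oxy]but-3-en-2-yl 3-methylbutanoate | C=C(C)[C@@H](OC(=O)CC(C)C)[C@H](O[Si](C)(C)C)c1cc(C(C)=O)ccc1F | intermediate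
8 | (1R,2R)-1-(5-acetyl-2-fluorophenyl)-1-hydroxy-3-methylbut-3-en-2-yl 3-methylbutanoate (present as its alkoxide, drawn neutral) | C=C(C)[C@@H](OC(=O)CC(C)C)[C@H](O)c1cc(C(C)=O)ccc1F | intermediate
9 | (1R,2R)-1-(5-acetyl-2-fluorophenyl)-2-hydroxy-3-methylbut-3-en-1-yl 3-methylbutanoate (present as its alkoxide, drawn neutral) | C=C(C)[C@@H](O)[C@H](OC(=O)CC(C)C)c1cc(C(C)=O)ccc1F | intermediate
10 | (2R,3R)-5-acetyl-2-(prop-1-en-2-yl)-2,3-dihydro-1-benzofuran-3-yl 3-methylbutanoate (cis) | C=C(C)[C@H]1Oc2ccc(C(C)=O)cc2[C@H]1OC(=O)CC(C)C | intermediate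
11 | (2R,3R)-5-[(1S)-1-hydroxyethyl]-2-(prop-1-en-2-yl)-2,3-dihydro-1-benzofuran-3-yl 3-methylbutanoate | C=C(C)[C@H]1Oc2ccc([C@H](C)O)cc2[C@H]1OC(=O)CC(C)C | intermediate
12 | (1S)-1-[(2R,3R)-3-[(3-methylbutanoyl)oxy]-2-(prop-1-en-2-yl)-2,3-dihydro-1-benzofuran-5-yl]ethyl 3-methylbut-2-enoate | C=C(C)[C@H]1Oc2ccc([C@H](C)OC(=O)C=C(C)C)cc2[C@H]1OC(=O)CC(C)C | intermediate
13 | (1S)-1-[(2R,3R)-2-(3-hydroxyprop-1-en-2-yl)-3-[(3-methylbutanoyl)oxy]-2,3-dihydro-1-benzofuran-5-yl]ethyl 3-methylbut-2-enoate | C=C(CO)[C@H]1Oc2ccc([C@H](C)OC(=O)C=C(C)C)cc2[C@H]1OC(=O)CC(C)C | intermediate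
14 | (1S)-1-[(2R,3R)-3-[(3-methylbutanoyl)oxy]-2-(3-oxoprop-1-en-2-yl)-2,3-dihydro-1-benzofuran-5-yl]ethyl 3-methylbut-2-enoate | C=C(C=O)[C@H]1Oc2ccc([C@H](C)OC(=O)C=C(C)C)cc2[C@H]1OC(=O)CC(C)C | target

Total step count: 7. Longest linear sequence: 6 steps (1, 3, 4, 5, 6, 7); step 2 is the one-step side branch.

**Steps most likely to fail**

Step 3. With the 2-methyl-branched allyl unit the chromium allylation may show poor syn or facial selectivity, the electron-poor aldehyde may dimerise reductively (pinacol coupling), and in the fluoride stage the C3 ester may be lost by elimination to the benzofuran. The fallback sets out from 3 and returns at 10, using reagent-controlled allylboration and a protecting group in place of the acyl shift. 2-Methylprop-2-en-1-ol is converted with MOMCl and i-Pr2NEt into 2-methylallyl methoxymethyl ether F1. Lithiation (s-BuLi, THF, −78 °C), trapping with (−)-Ipc2BOMe and treatment with BF3·OEt2 gives the (Z)-γ-alkoxyallylborane F2. F2 adds to 3 at −78 °C through a chair transition state (Z geometry gives syn, the isopinocampheyl groups direct attack to the Si face; NaBO3·4H2O work-up) to give syn alcohol F3. F3 is acylated with 5 (pyridine, DMAP) to ester F4. Me2BBr (CH2Cl2, −78 °C) removes the methoxymethyl group to give 9 as the free alcohol, and Cs2CO3 in DMF at 40 °C closes the ring by the same SNAr to 10; any ester that has shifted back to the C2 oxygen re-equilibrates under the base.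

Step 6. The selenium oxidation may be unselective: competing oxidation at the γ-methyl group of the senecioate, stalling at partial conversion, or acid-promoted ionisation of the two benzylic esters by the selenium acids. The fallback sets out from 12 and returns at 14. Ene-type allylic chlorination with N-chlorosuccinimide and catalytic PhSeCl (CH2Cl2, 20 °C) gives allylic chloride F5, and Ganem oxidation with N-methylmorpholine N-oxide (MeCN, 40 °C) converts it directly into 14, so step 7 is not needed.

Step 5. The senecioyl group may deconjugate to the 3-methylbut-3-enoate through a vinylketene, and the para-alkoxybenzylic carbinol may lose stereochemical integrity by ionisation under the HCl formed. The fallback sets out from 11 and returns at 12. Esterification with (diethoxyphosphoryl)acetic acid (DCC, catalytic DMAP, CH2Cl2) gives phosphonoacetate F6, and Horner–Wadsworth–Emmons olefination with acetone (NaH, THF, 0 to 20 °C) builds the C=C bond directly in conjugation to give 12.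

**Further compounds**
F1 | step 3 | 3-(methoxymethoxy)-2-methylprop-1-ene | C=C(C)COCOC
F2 | step 3 | (Z)-[3-(methoxymethoxy)-2-methylprop-2-en-1-yl]diisopinocampheylborane, from (−)-Ipc2BOMe | COCO/C=C(/C)CB([C@@H]1C[C@@H]2C[C@H]([C@H]1C)C2(C)C)[C@@H]1C[C@@H]2C[C@H]([C@H]1C)C2(C)C
F3 | step 3 | (1R,2R)-1-(5-acetyl-2-fluorophenyl)-2-(methoxymethoxy)-3-methylbut-3-en-1-ol | C=C(C)[C@@H](OCOC)[C@H](O)c1cc(C(C)=O)ccc1F
F4 | step 3 | (1R,2R)-1-(5-acetyl-2-fluorophenyl)-2-(methoxymethoxy)-3-methylbut-3-en-1-yl 3-methylbutanoate | C=C(C)[C@@H](OCOC)[C@H](OC(=O)CC(C)C)c1cc(C(C)=O)ccc1F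
F5 | step 6 | (1S)-1-[(2R,3R)-2-(3-chloroprop-1-en-2-yl)-3-[(3-methylbutanoyl)oxy]-2,3-dihydro-1-benzofuran-5-yl]ethyl 3-methylbut-2-enoate | C=C(CCl)[C@H]1Oc2ccc([C@H](C)OC(=O)C=C(C)C)cc2[C@H]1OC(=O)CC(C)C
F6 | step 5 | (1S)-1-[(2R,3R)-3-[(3-methylbutanoyl)oxy]-2-(prop-1-en-2-yl)-2,3-dihydro-1-benzofuran-5-yl]ethyl 2-(diethoxyphosphoryl)acetate | C=C(C)[C@H]1Oc2ccc([C@H](C)OC(=O)CP(=O)(OCC)OCC)cc2[C@H]1OC(=O)CC(C)C
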